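## The problem

The target is a cis-configured isoflavan-4-ol. Ring A is fused to the dihydropyran ring C and carries a free 5-OH and a 7-OMe; ring B sits on C3 and a secondary alcohol on C4, both centres R. The two stereocentres are contiguous and C3 lies alpha to C4, so at the 4-ketone stage C3 is configurationally labile. That rules out setting C3 early, but it allows one catalyst-controlled reduction to fix C4 and, through the 3-aryl group, C3 as well. The C4 alcohol is benzylic to a ring with oxygen at both ortho positions and at the para position; it ionises with traces of acid and must be unveiled last, under buffered fluoride. The 3-methylbut-2-enyl (prenyl) group next to the 4'-oxygen adds acid or closes to a dimethylchroman under Brønsted or strong Lewis acids, which limits every step after its introduction. Ring B is a 1,2,4,5-tetrasubstituted resorcinol monoether with prenyl at C5' beside the 4'-OH and not at C3' between the two oxygens, a pattern that electrophilic prenylation of a preformed resorcinol does not deliver cleanly. Ring A needs its two meta oxygens told apart, most simply through the peri relation of O5 to a C4 carbonyl. The feature that opens the key step is that the C2'(OMe)–C3'–C4'(O)–C5'(prenyl) edge of ring B maps onto a 1,1-dimethoxy-3-silyloxy diene with the prenyl group on its terminus. C1' and C6' then map onto the alkyne carbons of an ethynyl ketone whose carbonyl carbon becomes C3 and whose other substituent already holds C2, O1 and ring A.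

## Retrosynthesis

**23 to 22 to 21 (O–Si bonds, then C4–H).** The target 23 is reached from bis-silyl ether 22 by fluoride alone, so no acid meets the benzylic alcohol. Alcohol 22 is cut at C4–H back to racemic ketone 21. The neighbouring option, setting C3 first and reducing under substrate control, fails because C3 epimerises at the ketone stage. The chosen cut uses that lability: a dynamic kinetic transfer hydrogenation sets both centres. The precursor is stereochemically blank. The forward step needs racemisation faster than reduction and a catalyst that controls the carbonyl face.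

**21 to 20 to 19 (O5–Si, then O5–CH3).** Ring A of isoflavanone 19 is a symmetric dimethyl ether in which only the peri carbonyl distinguishes O5 from O7. An unsymmetrical phenol from the start would give two regioisomers on ring closure. The forward steps are a chelation-controlled demethylation (to 20) that spares 7-OMe, 2'-OMe, the silyl ether and the prenyl group, and a silylation (to 21) that turns the chelated phenol into an ordinary aryl ketone for the reduction.

**19 to 17 (C4–C4a).** Cutting O1–C2 instead would require an intermolecular acylation of ring A. Cutting C3–C1' would require arylation with a prenylated ring B halide that would itself have to be made regioselectively. The C4–C4a cut leaves ring A and O1–C2 in one simple aryl ether and exploits symmetry: both positions ortho to O1 are equivalent. Acid 17 is open-chain with one racemic centre. The forward Friedel–Crafts closure must be mild enough for the prenyl group.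

**17 to 15 to 13 to 12 (C3–C4, one carbon).** The carboxyl carbon is added to ketone 12 by methylenation (13), anti-Markovnikov hydration (15) and oxidation (17). The better-known methoxymethylene Wittig and hydrolysis route is set aside as first choice: it exposes an oxocarbenium ion and an aldehyde to acid with the very nucleophilic ring A tethered six atoms away. Ketone 12 is achiral. The forward sequence needs only chemoselectivity between a 1,1-disubstituted and a trisubstituted alkene.

**12 to 5 + 10 (C1'–C2' and C5'–C6', ring B).** Ring B is cut into diene 5 and ynone 10. Against prenylation of a ring B phenol, this cut fixes the prenyl position by the constitution of the diene. The diene also delivers the 2'-OMe, and the 4'-oxygen arrives already silylated. The precursors are an acyclic triene and a small aryloxymethyl ynone. The forward reaction must be regioselective and must close through the diene termini.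

**5 to 4 to 2 + 3, and 2 to 1.** The silyl dienol ether 5 comes from vinylogous ester 4 by gamma-deprotonation and O-silylation. Ketone 4 comes from C-acylation of ketene acetal 3 with acid chloride 2, made from acid 1. The prenyl group is therefore part of a commercial C7 acid.

**10 to 8 + 9, and 8 to 6 + 7.** The ynone is cut at the acyl–alkyne bond to Weinreb amide 8 and ethynyl Grignard reagent 9. Amide 8 is the ether of phenol 6 with chloroacetamide 7.

## Roads not taken

**Alternative 1:** Conjunctive cross-coupling.
- Cut: C4–C4a and C3–C1' across an alkene.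
- Forward step: the lithiated arene from A4 and (Z)-alkenyl boronate A3 form an ate complex. With aryl bromide A2, Pd(OAc)2 and a chiral ferrocenyl bisphosphine, the ring A aryl group shifts from boron to carbon while the ring B aryl group is delivered from palladium. Oxidation of the C–B bond gives A1.
- Merits: both stereocentres are set in one catalytic enantioselective step, C4 arrives directly as the alcohol, and three fragments converge. In stereochemical directness this road is better than the chosen one.
- Weak points: A2 must already carry prenyl at C5', so the ring B problem is moved, not solved. The migrating aryl group has two ortho oxygens and the alkene is internal, both demanding for the 1,2-shift. After A1, ring C still has to be closed at O1–C2 after removing one SEM group and the primary silyl ether, while the free C4 alcohol sits on a phloroglucinol-type ring; SEM removal needs acid or hot fluoride.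
- Comparison: the chosen plan offers a reduction of well-understood facial sense on a ketone, a ring B whose substitution is fixed by construction, and no acid once the C4 alcohol exists.

**Alternative 2:** Aryne insertion and oxa-Michael cascade.
- Cut: O1–C8a, C4–C4a and O1–C2.
- Forward step: CsF releases 3,5-dimethoxybenzyne from A7. The aryne inserts into the carboxyl C–O bond of acrylic acid A6, and the resulting ortho-hydroxyaryl vinyl ketone closes ring C to give racemic isoflavanone A5.
- Merits: this is the shortest way to the isoflavanone core, one step against steps 7 to 10 of the chosen route, and the 3-methoxy group of the aryne steers the regiochemistry.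
- Weak points: A6 again presupposes a correctly prenylated ring B. The aryne is generated beside a prenyl alkene and a polymerisable acrylate. A5 still needs 5-O-demethylation, and its methoxymethyl ether needs acid, so it would have to be exchanged before the reduction.
- Comparison: the endgame is the same as here. The chosen plan is longer in the middle but makes ring B with the prenyl group in place in about the number of operations A6 would cost.

**Alternative 3:** Danheiser benzannulation of ring A.
- Cut: C5–C6, C7–C8 and C4a–C5.
- Forward step: irradiation of diazo ketone A9 gives a vinylketene by Wolff rearrangement. This adds to methoxyethyne A10 and passes through a cyclobutenone and a dienylketene to phenol A8.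
- Merits: the 5-OH is formed free and the 7-OMe comes from the alkyne, so no demethylation is needed. Both stereocentres are set before ring A exists, when the C4 oxygen is only allylic. No Lewis acid is used after the prenyl group is in place. In these respects it is better than the chosen plan.
- Weak points: A9 is an enantiopure cis-disubstituted dihydropyran with a diazoacetyl group on the enol ether carbon and needs a long synthesis of its own. Carbene and ketene intermediates are generated near the prenyl alkene. A10 is volatile and unstable. Ring B must again be preformed.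
- Comparison: the chosen plan uses commercial ring A and ring B precursors, thermal and ionic steps only, and solves the C5' regiochemistry.

Key step: step 6

Remark on the chemistry: the target is read as the cis-(3R,4R) isomer, and the (R,R)-configured catalyst of step 13 is assigned by analogy with 4-chromanones and other aryl alkyl ketones, for which this ligand configuration gives the (R)-carbinol.

## Route

Step 1
Reactants: 1 5-methylhex-4-enoic acid
Product: 2 5-methylhex-4-enoyl chloride
Conditions: (COCl)2, DMF (cat.), CH2Cl2, 0 °C → rt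
Reagents that add atoms: oxalyl chloride, O=C(Cl)C(=O)Cl
Why: Acid chloride formation through the catalytic chloroiminium species from DMF; the by-products are gases and the isolated trisubstituted alkene is not attacked in the cold, dilute, non-polar medium.

Step 2
Reactants: 2 5-methylhex-4-enoyl chloride; 3 1,1-dimethoxyethene (2.2 equiv)
Product: 4 1,1-dimethoxy-7-methylocta-1,6-dien-3-one
Conditions: Et2O, 0 °C → rt
Reagents that add atoms: none
Why: C-Acylation of a ketene acetal: the nucleophilic CH2 carbon attacks the acid chloride and the dialkoxycarbenium ion loses a proton to give the vinylogous ester; the second equivalent of 3 consumes the HCl as methyl acetate and chloromethane, so the prenyl alkene sees no free acid.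

Step 3
Reactants: 4 1,1-dimethoxy-7-methylocta-1,6-dien-3-one
Product: 5 (3Z)-1,1-dimethoxy-7-methyl-3-{[tri(propan-2-yl)silyl]oxy}octa-1,3,6-triene
Conditions: iPr3SiOTf, Et3N, Et2O, 0 °C → rt; pentane extraction, used crude
Reagents that add atoms: tri(propan-2-yl)silyl trifluoromethanesulfonate, CC(C)[Si](C(C)C)(C(C)C)OS(=O)(=O)C(F)(F)F
Why: Soft enolisation of a vinylogous ester: O-silylation activates the carbonyl and Et3N removes a proton from C4, the only enolisable position; the Z enol ether (chain cis to the silyloxy group) is the thermodynamically preferred geometry, and the triisopropylsilyl group is chosen to survive to the last step.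

Step 4
Reactants: 6 3,5-dimethoxyphenol; 7 2-chloro-N-methoxy-N-methylacetamide
Product: 8 2-(3,5-dimethoxyphenoxy)-N-methoxy-N-methylacetamide
Conditions: K2CO3, NaI (cat.), acetone, reflux
Reagents that add atoms: none
Why: Williamson ether synthesis by SN2 displacement on an alpha-chloro amide; K2CO3 in acetone favours O- over C-alkylation of the electron-rich phenol.

Step 5
Reactants: 8 2-(3,5-dimethoxyphenoxy)-N-methoxy-N-methylacetamide; 9 ethynylmagnesium bromide
Product: 10 1-(3,5-dimethoxyphenoxy)but-3-yn-2-one
Conditions: THF, −78 → 0 °C; inverse quench into cold aq. NaHSO4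
Reagents that add atoms: none
Why: Weinreb ketone synthesis: the chelated tetrahedral magnesium adduct stops at mono-addition and collapses to the ynone on acidic quench, which also protonates the released amine before it can add to the ynone.

Step 6
Reactants: 5 (3Z)-1,1-dimethoxy-7-methyl-3-{[tri(propan-2-yl)silyl]oxy}octa-1,3,6-triene (1.3 equiv); 10 1-(3,5-dimethoxyphenoxy)but-3-yn-2-one
Product: 12 2-(3,5-dimethoxyphenoxy)-1-[2-methoxy-5-(3-methylbut-2-en-1-yl)-4-{[tri(propan-2-yl)silyl]oxy}phenyl]ethan-1-one, via cyclohexa-1,4-diene cycloadduct 11 (not isolated)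
Conditions: PhMe, 0 °C → rt, then 60 °C; SiO2, CH2Cl2, rt
Reagents that add atoms: none
Why: This is a normal-demand (4+2) cycloaddition of an electron-rich ketene acetal diene to an acetylenic ketone followed by aromatisation, the reaction type by which 1,1-dialkoxy-3-silyloxybutadienes and alkynyl ketones or propiolates give 4-acyl-3-alkoxyphenol derivatives. The silyl enol ether terminus C4 of 5, which carries the prenyl CH2, is the nucleophilic end and bonds to the unsubstituted beta-carbon of 10 (C5'–C6'), while the ketene acetal carbon bonds to the acyl-bearing carbon (C1'–C2'); the closure may be concerted and asynchronous or stepwise (Michael addition, then closure of the allenolate onto the dimethoxycarbenium ion), and both give 11. Ring B is thus closed in a six-membered (4+2) mode from a four-carbon and a two-carbon unit. Adduct 11 has a doubly allylic hydrogen para to the acetal carbon and should lose methanol on warming or on silica, while the silyl ether stays, so 12 arrives protected at O4'. The sp3 centre of 11 is destroyed on aromatisation, so no stereocentre results and the Z geometry of 5 matters only for rate (prenyl CH2 outside in the s-cis conformer). The step needs regioselectivity (prenyl meta to the acyl group and next to the silyloxy group), secured by the matched polarisation of both partners, and periselectivity for closure through the diene termini over a (3+3) Michael–aldol mode through the carbonyl, secured by working thermally without Lewis acid.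

Step 7
Reactants: 12 2-(3,5-dimethoxyphenoxy)-1-[2-methoxy-5-(3-methylbut-2-en-1-yl)-4-{[tri(propan-2-yl)silyl]oxy}phenyl]ethan-1-one
Product: 13 {4-[3-(3,5-dimethoxyphenoxy)prop-1-en-2-yl]-5-methoxy-2-(3-methylbut-2-en-1-yl)phenoxy}tri(propan-2-yl)silane
Conditions: Ph3PCH3Br, KN(SiMe3)2, THF, 0 °C; then 12, 0 °C → rt
Reagents that add atoms: methyltriphenylphosphonium bromide, C[P+](c1ccccc1)(c1ccccc1)c1ccccc1.[Br-]
Why: Wittig methylenation of an aryl ketone with the unstabilised ylide; the non-nucleophilic amide base leaves the aryl silyl ether alone and no acid is present that could cyclise the aryloxy ketone to a benzofuran.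

Step 8
Reactants: 13 {4-[3-(3,5-dimethoxyphenoxy)prop-1-en-2-yl]-5-methoxy-2-(3-methylbut-2-en-1-yl)phenoxy}tri(propan-2-yl)silane
Product: 15 racemic 3-(3,5-dimethoxyphenoxy)-2-[2-methoxy-5-(3-methylbut-2-en-1-yl)-4-{[tri(propan-2-yl)silyl]oxy}phenyl]propan-1-ol, via B-alkyl-9-borabicyclononane 14 (not isolated)
Conditions: 9-BBN, THF, 0 °C → rt; then NaBO3·4H2O, H2O, rt
Reagents that add atoms: sodium perborate (oxygen of 15), [Na+].[Na+].O[B-]1(O)OO[B-](O)(O)OO1; 9-borabicyclo[3.3.1]nonane (boron of intermediate 14 only), B1C2CCCC1CCC2
Why: Hydroboration–oxidation: 9-BBN places boron on the terminal carbon of the 1,1-disubstituted alkene and reacts orders of magnitude more slowly with the trisubstituted prenyl alkene; perborate oxidises the C–B bond under mildly basic conditions that the triisopropylsilyl ether tolerates. C3 is formed racemic, which is intended, since it is set in step 13.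

Step 9
Reactants: 15 racemic 3-(3,5-dimethoxyphenoxy)-2-[2-methoxy-5-(3-methylbut-2-en-1-yl)-4-{[tri(propan-2-yl)silyl]oxy}phenyl]propan-1-ol
Product: 17 racemic 3-(3,5-dimethoxyphenoxy)-2-[2-methoxy-5-(3-methylbut-2-en-1-yl)-4-{[tri(propan-2-yl)silyl]oxy}phenyl]propanoic acid, via aldehyde 16 (not isolated)
Conditions: TEMPO (20 mol%), PhI(OAc)2 (2.5 equiv), MeCN/H2O (1:1), 0 °C → rt
Reagents that add atoms: water, O
Why: Oxoammonium-catalysed alcohol oxidation with PhI(OAc)2 as terminal oxidant: the alcohol gives aldehyde 16, whose hydrate is oxidised on to the acid; the near-neutral medium avoids acid-induced attack of ring A on the aldehyde and beta-elimination of the aryloxide, and isolated alkenes are tolerated.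

Step 10
Reactants: 17 racemic 3-(3,5-dimethoxyphenoxy)-2-[2-methoxy-5-(3-methylbut-2-en-1-yl)-4-{[tri(propan-2-yl)silyl]oxy}phenyl]propanoic acid
Product: 19 racemic 5,7-dimethoxy-3-[2-methoxy-5-(3-methylbut-2-en-1-yl)-4-{[tri(propan-2-yl)silyl]oxy}phenyl]chroman-4-one, via mixed trifluoroacetic anhydride 18 (not isolated)
Conditions: (CF3CO)2O (1.5 equiv), CH2Cl2, 0 °C → rt
Reagents that add atoms: trifluoroacetic anhydride (atoms in intermediate 18 only), O=C(OC(=O)C(F)(F)F)C(F)(F)F
Why: Intramolecular Friedel–Crafts acylation through the mixed anhydride: the ring A carbon attacked is ortho to O1, ortho to one methoxy group and para to the other, and the two such positions are equivalent, so six-membered closure gives a single isoflavanone; only trifluoroacetic acid is released, cold and dilute, which the silyl-capped prenyl arene should tolerate.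

Step 11
Reactants: 19 racemic 5,7-dimethoxy-3-[2-methoxy-5-(3-methylbut-2-en-1-yl)-4-{[tri(propan-2-yl)silyl]oxy}phenyl]chroman-4-one
Product: 20 racemic 5-hydroxy-7-methoxy-3-[2-methoxy-5-(3-methylbut-2-en-1-yl)-4-{[tri(propan-2-yl)silyl]oxy}phenyl]chroman-4-one
Conditions: MgI2·OEt2 (2 equiv), PhMe, 60 °C; aq. NaH2PO4
Reagents that add atoms: none
Why: Chelation-controlled ether cleavage: magnesium binds the C4 carbonyl and O5 in a six-membered chelate and iodide removes the methyl group by SN2; the 7- and 2'-methoxy groups cannot chelate, and the neutral conditions spare the prenyl group and the silyl ether.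

Step 12
Reactants: 20 racemic 5-hydroxy-7-methoxy-3-[2-methoxy-5-(3-methylbut-2-en-1-yl)-4-{[tri(propan-2-yl)silyl]oxy}phenyl]chroman-4-one
Product: 21 racemic 5-[(tert-butyldimethylsilyl)oxy]-7-methoxy-3-[2-methoxy-5-(3-methylbut-2-en-1-yl)-4-{[tri(propan-2-yl)silyl]oxy}phenyl]chroman-4-one
Conditions: tBuMe2SiCl, imidazole, DMAP (cat.), DMF, rt → 40 °C
Reagents that add atoms: tert-butyldimethylsilyl chloride, CC(C)(C)[Si](C)(C)Cl
Why: Imidazole-mediated silylation of the chelated phenol; capping O5 makes the ketone an ordinary aryl ketone for the reduction and prevents the product of step 13 from being an ortho-hydroxybenzyl alcohol under the reducing conditions.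

Step 13
Reactants: 21 racemic 5-[(tert-butyldimethylsilyl)oxy]-7-methoxy-3-[2-methoxy-5-(3-methylbut-2-en-1-yl)-4-{[tri(propan-2-yl)silyl]oxy}phenyl]chroman-4-one
Product: 22 (3R,4R)-5-[(tert-butyldimethylsilyl)oxy]-7-methoxy-3-[2-methoxy-5-(3-methylbut-2-en-1-yl)-4-{[tri(propan-2-yl)silyl]oxy}phenyl]chroman-4-ol
Conditions: RuCl[(R,R)-TsDPEN](p-cymene) (3 mol%), HCO2H/Et3N (1:2), EtOAc, 40 °C
Reagents that add atoms: none
Why: Noyori–Ikariya asymmetric transfer hydrogenation with dynamic kinetic resolution: Et3N racemises C3 through the enol, the divalent ruthenium hydride with the (R,R)-ligand attacks the carbonyl face that gives 4R, and it reduces faster the ketone enantiomer whose 3-aryl group is anti to the incoming hydride, so the cis-(3R,4R) alcohol should result. The amine-rich medium keeps the electron-rich benzylic alcohol from ionising, and the catalyst does not reduce isolated alkenes.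

Step 14
Reactants: 22 (3R,4R)-5-[(tert-butyldimethylsilyl)oxy]-7-methoxy-3-[2-methoxy-5-(3-methylbut-2-en-1-yl)-4-{[tri(propan-2-yl)silyl]oxy}phenyl]chroman-4-ol
Product: 23 (3R,4R)-3-[4-hydroxy-2-methoxy-5-(3-methylbut-2-en-1-yl)phenyl]-7-methoxychromane-4,5-diol
Conditions: Bu4NF (2.5 equiv), AcOH (2.5 equiv), THF, 0 °C; pH 7 buffer
Reagents that add atoms: none
Why: Fluoride cleavage of both aryl silyl ethers through pentacoordinate silicon with phenoxide leaving groups; the acetic acid buffer protonates the phenoxides at once, so silyl migration to O4 and base-driven elimination are avoided, and nothing more acidic is present, so C4 and C3 are untouched.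

## Compound list

1 | 5-methylhex-4-enoic acid | CC(C)=CCCC(=O)O | starting material
2 | 5-methylhex-4-enoyl chloride | CC(C)=CCCC(=O)Cl | intermediate
3 | 1,1-dimethoxyethene | C=C(OC)OC | starting material
4 | 1,1-dimethoxy-7-methylocta-1,6-dien-3-one | COC(OC)=CC(=O)CCC=C(C)C | intermediate
5 | (3Z)-1,1-dimethoxy-7-methyl-3-{[tri(propan-2-yl)silyl]oxy}octa-1,3,6-triene | COC(OC)=C/C(O[Si](C(C)C)(C(C)C)C(C)C)=C/CC=C(C)C | intermediate
6 | 3,5-dimethoxyphenol | COc1cc(O)cc(OC)c1 | starting material
7 | 2-chloro-N-methoxy-N-methylacetamide | CON(C)C(=O)CCl | starting material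
8 | 2-(3,5-dimethoxyphenoxy)-N-methoxy-N-methylacetamide | CON(C)C(=O)COc1cc(OC)cc(OC)c1 | intermediate
9 | ethynylmagnesium bromide | C#C[Mg]Br | starting material
10 | 1-(3,5-dimethoxyphenoxy)but-3-yn-2-one | C#CC(=O)COc1cc(OC)cc(OC)c1 | intermediate
11 | racemic 2-(3,5-dimethoxyphenoxy)-1-[6,6-dimethoxy-3-(3-methylbut-2-en-1-yl)-4-{[tri(propan-2-yl)silyl]oxy}cyclohexa-1,4-dien-1-yl]ethan-1-one | COC1(OC)C=C(O[Si](C(C)C)(C(C)C)C(C)C)C(CC=C(C)C)C=C1C(=O)COc1cc(OC)cc(OC)c1 | intermediate (not isolated)
12 | 2-(3,5-dimethoxyphenoxy)-1-[2-methoxy-5-(3-methylbut-2-en-1-yl)-4-{[tri(propan-2-yl)silyl]oxy}phenyl]ethan-1-one | COc1cc(O[Si](C(C)C)(C(C)C)C(C)C)c(CC=C(C)C)cc1C(=O)COc1cc(OC)cc(OC)c1 | intermediate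
13 | {4-[3-(3,5-dimethoxyphenoxy)prop-1-en-2-yl]-5-methoxy-2-(3-methylbut-2-en-1-yl)phenoxy}tri(propan-2-yl)silane | C=C(COc1cc(OC)cc(OC)c1)c1cc(CC=C(C)C)c(O[Si](C(C)C)(C(C)C)C(C)C)cc1OC | intermediate
14 | racemic 9-{3-(3,5-dimethoxyphenoxy)-2-[2-methoxy-5-(3-methylbut-2-en-1-yl)-4-{[tri(propan-2-yl)silyl]oxy}phenyl]propyl}-9-borabicyclo[3.3.1]nonane | COc1cc(O[Si](C(C)C)(C(C)C)C(C)C)c(CC=C(C)C)cc1C(CB1C2CCCC1CCC2)COc1cc(OC)cc(OC)c1 | intermediate (not isolated)
15 | racemic 3-(3,5-dimethoxyphenoxy)-2-[2-methoxy-5-(3-methylbut-2-en-1-yl)-4-{[tri(propan-2-yl)silyl]oxy}phenyl]propan-1-ol | OCC(COc1cc(OC)cc(OC)c1)c1cc(CC=C(C)C)c(O[Si](C(C)C)(C(C)C)C(C)C)cc1OC | intermediate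
16 | racemic 3-(3,5-dimethoxyphenoxy)-2-[2-methoxy-5-(3-methylbut-2-en-1-yl)-4-{[tri(propan-2-yl)silyl]oxy}phenyl]propanal | O=CC(COc1cc(OC)cc(OC)c1)c1cc(CC=C(C)C)c(O[Si](C(C)C)(C(C)C)C(C)C)cc1OC | intermediate (not isolated)
17 | racemic 3-(3,5-dimethoxyphenoxy)-2-[2-methoxy-5-(3-methylbut-2-en-1-yl)-4-{[tri(propan-2-yl)silyl]oxy}phenyl]propanoic acid | OC(=O)C(COc1cc(OC)cc(OC)c1)c1cc(CC=C(C)C)c(O[Si](C(C)C)(C(C)C)C(C)C)cc1OC | intermediate
18 | racemic mixed anhydride of 17 with trifluoroacetic acid | FC(F)(F)C(=O)OC(=O)C(COc1cc(OC)cc(OC)c1)c1cc(CC=C(C)C)c(O[Si](C(C)C)(C(C)C)C(C)C)cc1OC | intermediate (not isolated)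
19 | racemic 5,7-dimethoxy-3-[2-methoxy-5-(3-methylbut-2-en-1-yl)-4-{[tri(propan-2-yl)silyl]oxy}phenyl]chroman-4-one | COc1cc(OC)c2c(c1)OCC(c1cc(CC=C(C)C)c(O[Si](C(C)C)(C(C)C)C(C)C)cc1OC)C2=O | intermediate
20 | racemic 5-hydroxy-7-methoxy-3-[2-methoxy-5-(3-methylbut-2-en-1-yl)-4-{[tri(propan-2-yl)silyl]oxy}phenyl]chroman-4-one | COc1cc(O)c2c(c1)OCC(c1cc(CC=C(C)C)c(O[Si](C(C)C)(C(C)C)C(C)C)cc1OC)C2=O | intermediate
21 | racemic 5-[(tert-butyldimethylsilyl)oxy]-7-methoxy-3-[2-methoxy-5-(3-methylbut-2-en-1-yl)-4-{[tri(propan-2-yl)silyl]oxy}phenyl]chroman-4-one | COc1cc(O[Si](C)(C)C(C)(C)C)c2c(c1)OCC(c1cc(CC=C(C)C)c(O[Si](C(C)C)(C(C)C)C(C)C)cc1OC)C2=O | intermediate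
22 | (3R,4R)-5-[(tert-butyldimethylsilyl)oxy]-7-methoxy-3-[2-methoxy-5-(3-methylbut-2-en-1-yl)-4-{[tri(propan-2-yl)silyl]oxy}phenyl]chroman-4-ol (cis) | COc1cc(O[Si](C)(C)C(C)(C)C)c2c(c1)OC[C@@H](c1cc(CC=C(C)C)c(O[Si](C(C)C)(C(C)C)C(C)C)cc1OC)[C@H]2O | intermediate
23 | (3R,4R)-3-[4-hydroxy-2-methoxy-5-(3-methylbut-2-en-1-yl)phenyl]-7-methoxychromane-4,5-diol (cis) | COc1cc(O)c2c(c1)OC[C@@H](c1cc(CC=C(C)C)c(O)cc1OC)[C@H]2O | target

## Step count and risks

Total: 14 steps. Longest linear sequence: 12 steps (steps 1–3 and 6–14); the ynone branch (steps 4 and 5) joins at step 6.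

**Step 6 (key step).** The most likely failure is loss of the partners before they combine. The ketene acetal diene is destroyed by protic species, including the methanol set free on aromatisation, and the aryloxymethyl ynone can oligomerise while the substituted diene terminus reacts slowly. Fallback: the same diene 5 is combined with methyl propiolate, a robust dienophile that can be used in excess at 80 °C in PhMe, to give methyl 2-methoxy-5-(3-methylbut-2-en-1-yl)-4-{[tri(propan-2-yl)silyl]oxy}benzoate F1. This is converted with MeNH(OMe)·HCl and iPrMgCl in THF into the Weinreb amide F2. Treatment of F2 with LiCH2Cl (from ICH2Cl and MeLi·LiBr, THF, −78 °C) gives the chloromethyl ketone F3. O-Alkylation of phenol 6 with F3 (K2CO3, acetone) rejoins the route at 12. Ring B is still made by the same benzannulation, and the aryloxymethyl unit is attached afterwards.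

**Step 8.** Hydroboration of the hindered, ortho-substituted 1,1-diaryl-type alkene may be slow, and forcing it could let the prenyl alkene react. Fallback: ketone 12 is treated with the ylide from (methoxymethyl)triphenylphosphonium chloride and KN(SiMe3)2 to give the methyl enol ether F4 (E/Z mixture). Brief hydrolysis with 1 M aqueous HCl in THF at 0 °C gives aldehyde 16, and oxidation with NaClO2, NaH2PO4 and excess 2-methylbut-2-ene rejoins the route at 17. This avoids hydroboration altogether; the price is a short exposure of the aldehyde to acid beside the nucleophilic ring A.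

**Step 10.** Trifluoroacetic acid may add to or cyclise the prenyl alkene, and trifluoroacetic anhydride may trifluoroacetylate ring A instead of activating the acid. Fallback: acid 17 is coupled with Me2NH·HCl (EDC·HCl, HOBt, iPr2NEt, CH2Cl2) to the N,N-dimethylamide F5. Activation with Tf2O and 2-chloropyridine in CH2Cl2 at −78 → 0 °C, followed by aqueous NaHCO3, closes ring C in a base-buffered Vilsmeier–Haack-type acylation and rejoins the route at 19.

**Step 13.** Hydride transfer to a ketone flanked by the peri silyloxy group may be slow. Amine-induced retro-oxa-Michael opening of ring C, or incomplete racemisation of C3, could then erode yield or enantiomeric purity. Fallback: ketone 21 is reduced with LiBH(sBu)3 in THF at −78 °C, where attack anti to the 3-aryl group should give the racemic cis alcohol F6. The enantiomers are separated by preparative chromatography on a chiral stationary phase, giving 22 and its (3S,4S) enantiomer F7. F7 is returned to 21 by Dess–Martin oxidation, since C3 racemises at the ketone stage. The route is rejoined at 22.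

## Further compounds

F1 | step 6 | methyl 2-methoxy-5-(3-methylbut-2-en-1-yl)-4-{[tri(propan-2-yl)silyl]oxy}benzoate | COC(=O)c1cc(CC=C(C)C)c(O[Si](C(C)C)(C(C)C)C(C)C)cc1OC
F2 | step 6 | N,2-dimethoxy-N-methyl-5-(3-methylbut-2-en-1-yl)-4-{[tri(propan-2-yl)silyl]oxy}benzamide | CON(C)C(=O)c1cc(CC=C(C)C)c(O[Si](C(C)C)(C(C)C)C(C)C)cc1OC
F3 | step 6 | 2-chloro-1-[2-methoxy-5-(3-methylbut-2-en-1-yl)-4-{[tri(propan-2-yl)silyl]oxy}phenyl]ethan-1-one | ClCC(=O)c1cc(CC=C(C)C)c(O[Si](C(C)C)(C(C)C)C(C)C)cc1OC
F4 | step 8 | {4-[3-(3,5-dimethoxyphenoxy)-1-methoxyprop-1-en-2-yl]-5-methoxy-2-(3-methylbut-2-en-1-yl)phenoxy}tri(propan-2-yl)silane (E/Z mixture) | COC=C(COc1cc(OC)cc(OC)c1)c1cc(CC=C(C)C)c(O[Si](C(C)C)(C(C)C)C(C)C)cc1OC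
F5 | step 10 | racemic 3-(3,5-dimethoxyphenoxy)-2-[2-methoxy-5-(3-methylbut-2-en-1-yl)-4-{[tri(propan-2-yl)silyl]oxy}phenyl]-N,N-dimethylpropanamide | CN(C)C(=O)C(COc1cc(OC)cc(OC)c1)c1cc(CC=C(C)C)c(O[Si](C(C)C)(C(C)C)C(C)C)cc1OC
F6 | step 13 | racemic cis-5-[(tert-butyldimethylsilyl)oxy]-7-methoxy-3-[2-methoxy-5-(3-methylbut-2-en-1-yl)-4-{[tri(propan-2-yl)silyl]oxy}phenyl]chroman-4-ol (both enantiomers) | COc1cc(O[Si](C)(C)C(C)(C)C)c2c(c1)OC[C@@H](c1cc(CC=C(C)C)c(O[Si](C(C)C)(C(C)C)C(C)C)cc1OC)[C@H]2O.COc1cc(O[Si](C)(C)C(C)(C)C)c2c(c1)OC[C@H](c1cc(CC=C(C)C)c(O[Si](C(C)C)(C(C)C)C(C)C)cc1OC)[C@@H]2O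
F7 | step 13 | (3S,4S)-5-[(tert-butyldimethylsilyl)oxy]-7-methoxy-3-[2-methoxy-5-(3-methylbut-2-en-1-yl)-4-{[tri(propan-2-yl)silyl]oxy}phenyl]chroman-4-ol | COc1cc(O[Si](C)(C)C(C)(C)C)c2c(c1)OC[C@H](c1cc(CC=C(C)C)c(O[Si](C(C)C)(C(C)C)C(C)C)cc1OC)[C@@H]2O
A1 | alternative 1 | protected open-chain 1,2-diaryl-1,3-diol with the C4 alcohol free (configuration as in the target) | CC(C)(C)[Si](C)(C)OC[C@@H](c1cc(CC=C(C)C)c(O[Si](C)(C)C(C)(C)C)cc1OC)[C@H](c1c(OCOCC[Si](C)(C)C)cc(OC)cc1OCOCC[Si](C)(C)C)O
A2 | alternative 1 | [4-bromo-5-methoxy-2-(3-methylbut-2-en-1-yl)phenoxy](tert-butyl)dimethylsilane | COc1cc(O[Si](C)(C)C(C)(C)C)c(CC=C(C)C)cc1Br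
A3 | alternative 1 | (Z)-tert-butyldimethyl{[3-(4,4,5,5-tetramethyl-1,3,2-dioxaborolan-2-yl)prop-2-en-1-yl]oxy}silane | CC(C)(C)[Si](C)(C)OC/C=C\B1OC(C)(C)C(C)(C)O1
A4 | alternative 1 | 1-methoxy-3,5-bis{[2-(trimethylsilyl)ethoxy]methoxy}benzene | COc1cc(OCOCC[Si](C)(C)C)cc(OCOCC[Si](C)(C)C)c1
A5 | alternative 2 | racemic 5,7-dimethoxy-3-[2-methoxy-4-(methoxymethoxy)-5-(3-methylbut-2-en-1-yl)phenyl]chroman-4-one | COc1cc(OC)c2c(c1)OCC(c1cc(CC=C(C)C)c(OCOC)cc1OC)C2=O
A6 | alternative 2 | 2-[2-methoxy-4-(methoxymethoxy)-5-(3-methylbut-2-en-1-yl)phenyl]prop-2-enoic acid | C=C(C(=O)O)c1cc(CC=C(C)C)c(OCOC)cc1OC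
A7 | alternative 2 | 3,5-dimethoxy-2-(trimethylsilyl)phenyl trifluoromethanesulfonate | COc1cc(OC)c([Si](C)(C)C)c(OS(=O)(=O)C(F)(F)F)c1
A8 | alternative 3 | (3R,4R)-4-[(tert-butyldimethylsilyl)oxy]-3-[4-[(tert-butyldimethylsilyl)oxy]-2-methoxy-5-(3-methylbut-2-en-1-yl)phenyl]-7-methoxychroman-5-ol | COc1cc(O)c2c(c1)OC[C@@H](c1cc(CC=C(C)C)c(O[Si](C)(C)C(C)(C)C)cc1OC)[C@H]2O[Si](C)(C)C(C)(C)C
A9 | alternative 3 | 2-diazo-1-{cis-4-[(tert-butyldimethylsilyl)oxy]-3-[4-[(tert-butyldimethylsilyl)oxy]-2-methoxy-5-(3-methylbut-2-en-1-yl)phenyl]-3,4-dihydro-2H-pyran-6-yl}ethan-1-one (configuration as in the target) | [N-]=[N+]=CC(=O)C1=C[C@H](O[Si](C)(C)C(C)(C)C)[C@H](c2cc(CC=C(C)C)c(O[Si](C)(C)C(C)(C)C)cc2OC)CO1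
A10 | alternative 3 | methoxyethyne | COC#C
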